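**Retrosynthetic overview** (C1 bears C7H2OBz, C2 is the ring CH=, C3 bears OBz, C4–C6 bear OH)
- Target ⇐ acid release from a 4,5-cis-acetonide/6-O-TBS dibenzoate ⇐ C3,C7-diol obtained by trans→cis acetonide migration.
- Cyclohexene (the only carbocycle, closed after all four stereocentres exist) ⇐ ring-closing metathesis across C1=C2 ⇐ methylenation of a C1 ketone.
- Ketone ⇐ intermolecular boron syn-aldol forming C5–C6 (sets C5 and C6): bis-O-TBS dihydroxyacetone (C7–C1–C6) + trans-4-formyl-5-vinyl-dioxolane (C5–C2; C3 and C4 from D-tartrate).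
- Ring order: dioxolane (chiral pool) → cyclohexene (metathesis) → dioxolane re-fused cis (migration) → dioxolane cleaved.

Assumption: 1,3-dihydroxyacetone is bought as its dimer and drawn and counted as the monomer; TBS = tert-butyldimethylsilyl, TES = triethylsilyl, Bz = benzoyl.

**Route**

Step 1
Reactants: 1 dimethyl (4S,5S)-2,2-dimethyl-1,3-dioxolane-4,5-dicarboxylate (dimethyl 2,3-O-isopropylidene-D-tartrate)
Product: 2 [(4R,5R)-2,2-dimethyl-1,3-dioxolane-4,5-diyl]dimethanol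
Conditions: LiAlH4 (1.5 equiv), THF, 0 °C → reflux; H2O, 15% NaOH, H2O
Reagents that add atoms: none
Why: Hydride reduction of both esters to primary alcohols leaves the two stereocentres untouched (the descriptors change from S to R only because substituent priorities change).

Step 2
Reactants: 2 [(4R,5R)-2,2-dimethyl-1,3-dioxolane-4,5-diyl]dimethanol
Product: 4 [(4R,5R)-5-(TBSO-methyl)-2,2-dimethyl-1,3-dioxolan-4-yl]methanol, via monosodium alkoxide 3 (not isolated)
Conditions: NaH (1.0 equiv), THF, 0 °C → rt, 45 min; TBSCl (1.0 equiv), rt, 1 h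
Reagents that add atoms: tert-butyldimethylsilyl chloride, CC(C)(C)[Si](C)(C)Cl
Why: Monosilylation of a C2-symmetric diol through its poorly soluble monosodium alkoxide (Williamson-type O-silylation) gives one product whichever hydroxyl reacts and suppresses disilylation.

Step 3
Reactants: 4 [(4R,5R)-5-(TBSO-methyl)-2,2-dimethyl-1,3-dioxolan-4-yl]methanol
Product: 5 (4S,5R)-5-(TBSO-methyl)-2,2-dimethyl-1,3-dioxolane-4-carbaldehyde
Conditions: Dess–Martin periodinane (1.2 equiv), CH2Cl2, 0 °C → rt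
Reagents that add atoms: none
Why: Dess–Martin oxidation stops at the aldehyde under near-neutral conditions, keeping the acetonide, the silyl ether and the trans-dioxolane configuration.

Step 4
Reactants: 5 (4S,5R)-5-(TBSO-methyl)-2,2-dimethyl-1,3-dioxolane-4-carbaldehyde
Product: 6 tert-butyl{[(4R,5R)-5-ethenyl-2,2-dimethyl-1,3-dioxolan-4-yl]methoxy}dimethylsilane
Conditions: Ph3PCH3Br (1.5 equiv), KN(SiMe3)2 (1.4 equiv), THF, 0 °C; then 5, −78 °C → rt
Reagents that add atoms: methyltriphenylphosphonium bromide, C[P+](c1ccccc1)(c1ccccc1)c1ccccc1.[Br-]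
Why: Wittig methylenation with the non-stabilised ylide gives the terminal alkene, and any reversible enolisation would only return the more stable trans-dioxolane.

Step 5
Reactants: 6 tert-butyl{[(4R,5R)-5-ethenyl-2,2-dimethyl-1,3-dioxolan-4-yl]methoxy}dimethylsilane
Product: 7 [(4R,5R)-5-ethenyl-2,2-dimethyl-1,3-dioxolan-4-yl]methanol
Conditions: Bu4NF (1.1 equiv), THF, 0 °C → rt
Reagents that add atoms: none
Why: Fluoride-mediated desilylation, driven by the strong Si–F bond, frees the primary alcohol without touching the acetonide or the alkene.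

Step 6
Reactants: 7 [(4R,5R)-5-ethenyl-2,2-dimethyl-1,3-dioxolan-4-yl]methanol
Product: 8 (4S,5R)-5-ethenyl-2,2-dimethyl-1,3-dioxolane-4-carbaldehyde
Conditions: Dess–Martin periodinane (1.2 equiv), CH2Cl2, 0 °C → rt; volatile, used crude at once
Reagents that add atoms: none
Why: Dess–Martin oxidation gives the α-alkoxy aldehyde without over-oxidation or epimerisation of the trans-dioxolane.

Step 7
Reactants: 9 1,3-dihydroxyacetone
Product: 10 1,3-bis(TBSO)propan-2-one
Conditions: TBSCl (2.2 equiv), imidazole (4.4 equiv), DMF, 0 °C → rt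
Reagents that add atoms: tert-butyldimethylsilyl chloride, CC(C)(C)[Si](C)(C)Cl
Why: Imidazole-promoted silylation (Corey protocol) caps both primary hydroxyls as the dimer cracks to the monomer.

Step 8
Reactants: 10 1,3-bis(TBSO)propan-2-one; 8 (4S,5R)-5-ethenyl-2,2-dimethyl-1,3-dioxolane-4-carbaldehyde
Product: 13 (3R,4S)-1,3-bis(TBSO)-4-[(4R,5R)-5-ethenyl-2,2-dimethyl-1,3-dioxolan-4-yl]-4-hydroxybutan-2-one, via (Z)-dicyclohexylboron enolate 11 (not isolated), via dicyclohexylboron aldolate 12 (not isolated)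
Conditions: (c-C6H11)2BCl (1.6 equiv), Et3N (1.8 equiv), Et2O, −78 → 0 °C; 8, −78 → 0 °C; then pH 7 buffer, MeOH, 30% H2O2, 0 °C
Reagents that add atoms: none
Why: In this boron-mediated aldol addition the α-silyloxy ketone forms the (Z)-enolborinate, whose Zimmerman–Traxler chair gives the 5,6-syn relationship (C6), while attack anti to the aldehyde α C–O bond (Cornforth/polar Felkin–Anh control from C4) gives the 4,5-anti relationship (C5).

Step 9
Reactants: 13 (3R,4S)-1,3-bis(TBSO)-4-[(4R,5R)-5-ethenyl-2,2-dimethyl-1,3-dioxolan-4-yl]-4-hydroxybutan-2-one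
Product: 14 (3R,4S)-1,3-bis(TBSO)-4-[(4S,5R)-5-ethenyl-2,2-dimethyl-1,3-dioxolan-4-yl]-4-(TESO)butan-2-one
Conditions: Et3SiOTf (1.3 equiv), 2,6-lutidine (2.0 equiv), CH2Cl2, −78 °C
Reagents that add atoms: triethylsilyl trifluoromethanesulfonate, CC[Si](CC)(CC)OS(=O)(=O)C(F)(F)F
Why: Silyl triflate silylation with a hindered base at low temperature caps the C5 hydroxyl before retro-aldol or β-elimination can occur, with a group that can later be removed beside the secondary TBS ether.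

Step 10
Reactants: 14 (3R,4S)-1,3-bis(TBSO)-4-[(4S,5R)-5-ethenyl-2,2-dimethyl-1,3-dioxolan-4-yl]-4-(TESO)butan-2-one
Product: 15 (3S,4S)-3-(TBSO)-2-(TBSO-methyl)-4-[(4S,5R)-5-ethenyl-2,2-dimethyl-1,3-dioxolan-4-yl]-4-(TESO)but-1-ene
Conditions: Cp2Ti(μ-CH2)(μ-Cl)AlMe2 (Tebbe reagent, 1.5 equiv, toluene solution), pyridine (cat.), THF, −40 → 0 °C; 0.1 M NaOH quench
Reagents that add atoms: Tebbe reagent Cp2Ti(μ-CH2)(μ-Cl)AlMe2, C[Al-]1(C)C[Ti](C2C=CC=C2)(C2C=CC=C2)[Cl+]1
Why: Tebbe methylenation (via Cp2Ti=CH2 and an oxatitanacyclobutane) is non-basic, so the hindered ketone is olefinated without epimerising C6 or eliminating the β-silyloxy group.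

Step 11
Reactants: 15 (3S,4S)-3-(TBSO)-2-(TBSO-methyl)-4-[(4S,5R)-5-ethenyl-2,2-dimethyl-1,3-dioxolan-4-yl]-4-(TESO)but-1-ene
Product: 16 (3aS,4S,5S,7aR)-5-(TBSO)-6-(TBSO-methyl)-2,2-dimethyl-4-(TESO)-3a,4,5,7a-tetrahydro-1,3-benzodioxole
Conditions: second-generation Grubbs catalyst (H2IMes)(PCy3)Cl2Ru=CHPh (7 mol%), toluene (0.005 M), 80 °C
Reagents that add atoms: none
Why: In this ring-closing olefin metathesis the Ru carbene loads on the vinyl group and closes onto the 1,1-disubstituted alkene to give the trisubstituted cyclohexene with loss of ethene, no stereocentre being involved.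

Step 12
Reactants: 16 (3aS,4S,5S,7aR)-5-(TBSO)-6-(TBSO-methyl)-2,2-dimethyl-4-(TESO)-3a,4,5,7a-tetrahydro-1,3-benzodioxole
Product: 17 (3aR,4S,5S,7aR)-5-(TBSO)-6-(hydroxymethyl)-2,2-dimethyl-3a,4,5,7a-tetrahydro-1,3-benzodioxol-4-ol
Conditions: HF·pyridine, pyridine, THF, 0 °C → rt
Reagents that add atoms: none
Why: Chemoselective desilylation with buffered HF cleaves the secondary TES ether and the primary TBS ether much faster than the hindered secondary TBS ether at C6 and leaves the acetonide in place.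

Step 13
Reactants: 17 (3aR,4S,5S,7aR)-5-(TBSO)-6-(hydroxymethyl)-2,2-dimethyl-3a,4,5,7a-tetrahydro-1,3-benzodioxol-4-ol
Product: 18 (3aS,4R,7S,7aS)-7-(TBSO)-6-(hydroxymethyl)-2,2-dimethyl-3a,4,7,7a-tetrahydro-1,3-benzodioxol-4-ol
Conditions: camphorsulfonic acid (10 mol%), dry acetone, rt
Reagents that add atoms: none
Why: Acid-catalysed acetonide migration (intramolecular transketalisation) moves the strained trans-fused dioxolane onto the cis C4/C5 diol, the thermodynamically favoured cis-fused isomer, which frees only the C3 hydroxyl and breaks no C–O bond at a stereocentre.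

Step 14
Reactants: 18 (3aS,4R,7S,7aS)-7-(TBSO)-6-(hydroxymethyl)-2,2-dimethyl-3a,4,7,7a-tetrahydro-1,3-benzodioxol-4-ol
Product: 19 [(3aS,4R,7S,7aS)-4-(benzoyloxy)-7-(TBSO)-2,2-dimethyl-3a,4,7,7a-tetrahydro-1,3-benzodioxol-6-yl]methyl benzoate
Conditions: BzCl (3.0 equiv), pyridine, DMAP (10 mol%), CH2Cl2, 0 °C → rt
Reagents that add atoms: benzoyl chloride, O=C(Cl)c1ccccc1
Why: DMAP-catalysed acylation esterifies the only two free hydroxyls (primary C7–OH and secondary allylic C3–OH) with retention at C3.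

Step 15
Reactants: 19 [(3aS,4R,7S,7aS)-4-(benzoyloxy)-7-(TBSO)-2,2-dimethyl-3a,4,7,7a-tetrahydro-1,3-benzodioxol-6-yl]methyl benzoate
Product: 20 [(3R,4R,5R,6S)-3-(benzoyloxy)-4,5,6-trihydroxycyclohex-1-en-1-yl]methyl benzoate
Conditions: CF3CO2H/H2O (4:1), 0 °C → rt; toluene co-evaporation
Reagents that add atoms: none
Why: Acid hydrolysis cleaves the isopropylidene ketal and the TBS ether in one operation while the benzoates are stable to cold aqueous trifluoroacetic acid, so all four stereocentres and both esters arrive unchanged.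

**Compound list**

1 | dimethyl (4S,5S)-2,2-dimethyl-1,3-dioxolane-4,5-dicarboxylate | COC(=O)[C@H]1OC(C)(C)O[C@@H]1C(=O)OC | starting material
2 | [(4R,5R)-2,2-dimethyl-1,3-dioxolane-4,5-diyl]dimethanol | OC[C@H]1OC(C)(C)O[C@@H]1CO | intermediate
3 | monosodium alkoxide of 2 | [Na+].[O-]C[C@H]1OC(C)(C)O[C@@H]1CO | intermediate
4 | [(4R,5R)-5-(TBSO-methyl)-2,2-dimethyl-1,3-dioxolan-4-yl]methanol | OC[C@H]1OC(C)(C)O[C@@H]1CO[Si](C)(C)C(C)(C)C | intermediate
5 | (4S,5R)-5-(TBSO-methyl)-2,2-dimethyl-1,3-dioxolane-4-carbaldehyde | O=C[C@H]1OC(C)(C)O[C@@H]1CO[Si](C)(C)C(C)(C)C | intermediate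
6 | tert-butyl{[(4R,5R)-5-ethenyl-2,2-dimethyl-1,3-dioxolan-4-yl]methoxy}dimethylsilane | C=C[C@H]1OC(C)(C)O[C@@H]1CO[Si](C)(C)C(C)(C)C | intermediate
7 | [(4R,5R)-5-ethenyl-2,2-dimethyl-1,3-dioxolan-4-yl]methanol | C=C[C@H]1OC(C)(C)O[C@@H]1CO | intermediate
8 | (4S,5R)-5-ethenyl-2,2-dimethyl-1,3-dioxolane-4-carbaldehyde | C=C[C@H]1OC(C)(C)O[C@@H]1C=O | intermediate
9 | 1,3-dihydroxyacetone | O=C(CO)CO | starting material
10 | 1,3-bis(TBSO)propan-2-one | CC(C)(C)[Si](C)(C)OCC(=O)CO[Si](C)(C)C(C)(C)C | intermediate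
11 | (Z)-1,3-bis(TBSO)prop-1-en-2-yl dicyclohexylborinate | CC(C)(C)[Si](C)(C)OC/C(OB(C1CCCCC1)C1CCCCC1)=C/O[Si](C)(C)C(C)(C)C | intermediate
12 | O-dicyclohexylboryl aldolate of 13 | CC(C)(C)[Si](C)(C)OCC(=O)[C@H](O[Si](C)(C)C(C)(C)C)[C@@H](OB(C1CCCCC1)C1CCCCC1)[C@H]1OC(C)(C)O[C@@H]1C=C | intermediate
13 | (3R,4S)-1,3-bis(TBSO)-4-[(4R,5R)-5-ethenyl-2,2-dimethyl-1,3-dioxolan-4-yl]-4-hydroxybutan-2-one | CC(C)(C)[Si](C)(C)OCC(=O)[C@H](O[Si](C)(C)C(C)(C)C)[C@@H](O)[C@H]1OC(C)(C)O[C@@H]1C=C | intermediate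
14 | (3R,4S)-1,3-bis(TBSO)-4-[(4S,5R)-5-ethenyl-2,2-dimethyl-1,3-dioxolan-4-yl]-4-(TESO)butan-2-one | CC(C)(C)[Si](C)(C)OCC(=O)[C@H](O[Si](C)(C)C(C)(C)C)[C@@H](O[Si](CC)(CC)CC)[C@H]1OC(C)(C)O[C@@H]1C=C | intermediate
15 | (3S,4S)-3-(TBSO)-2-(TBSO-methyl)-4-[(4S,5R)-5-ethenyl-2,2-dimethyl-1,3-dioxolan-4-yl]-4-(TESO)but-1-ene | CC(C)(C)[Si](C)(C)OCC(=C)[C@H](O[Si](C)(C)C(C)(C)C)[C@@H](O[Si](CC)(CC)CC)[C@H]1OC(C)(C)O[C@@H]1C=C | intermediate
16 | (3aS,4S,5S,7aR)-5-(TBSO)-6-(TBSO-methyl)-2,2-dimethyl-4-(TESO)-3a,4,5,7a-tetrahydro-1,3-benzodioxole | CC(C)(C)[Si](C)(C)OCC1=C[C@H]2OC(C)(C)O[C@@H]2[C@H](O[Si](CC)(CC)CC)[C@H]1O[Si](C)(C)C(C)(C)C | intermediate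
17 | (3aR,4S,5S,7aR)-5-(TBSO)-6-(hydroxymethyl)-2,2-dimethyl-3a,4,5,7a-tetrahydro-1,3-benzodioxol-4-ol | OCC1=C[C@H]2OC(C)(C)O[C@@H]2[C@H](O)[C@H]1O[Si](C)(C)C(C)(C)C | intermediate
18 | (3aS,4R,7S,7aS)-7-(TBSO)-6-(hydroxymethyl)-2,2-dimethyl-3a,4,7,7a-tetrahydro-1,3-benzodioxol-4-ol | OCC1=C[C@@H](O)[C@@H]2OC(C)(C)O[C@@H]2[C@H]1O[Si](C)(C)C(C)(C)C | intermediate
19 | [(3aS,4R,7S,7aS)-4-(benzoyloxy)-7-(TBSO)-2,2-dimethyl-3a,4,7,7a-tetrahydro-1,3-benzodioxol-6-yl]methyl benzoate | O=C(OCC1=C[C@@H](OC(=O)c2ccccc2)[C@@H]2OC(C)(C)O[C@@H]2[C@H]1O[Si](C)(C)C(C)(C)C)c1ccccc1 | intermediate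
20 | [(3R,4R,5R,6S)-3-(benzoyloxy)-4,5,6-trihydroxycyclohex-1-en-1-yl]methyl benzoate | O=C(OCC1=C[C@@H](OC(=O)c2ccccc2)[C@H](O)[C@H](O)[C@H]1O)c1ccccc1 | target

**Step count and risks**

Total step count: 15. Longest linear sequence: 14 steps (1 → 20 through steps 1–6 and 8–15); the ketone arm is one step (step 7).

Step 8 (aldol) is the most likely to fail, because both the syn/anti ratio and the facial selectivity rest on substrate control and the minor diastereomers must be separated. The fallback sets out from 10 (with 8) and comes back at 13. It replaces the preformed boron enolate by catalyst-controlled enamine catalysis: 10 (3 equiv) and 8 are stirred with O-tert-butyl-L-threonine (20 mol%) and 5-methyl-1H-tetrazole (10 mol%) in wet N-methylpyrrolidone at 4 °C. The primary-amine (Z)-enamine is expected to give the syn-(3R,4S) aldol, which matches the aldehyde's own facial bias, and the product is 13 itself, so no new compound arises (F0).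

Step 11 (metathesis) may stall, because the 1,1-disubstituted alkene is flanked by two bulky silyloxy groups. The fallback sets out from 15 and comes back at 17. The desilylation is done first (HF·pyridine, pyridine, THF, 0 °C → rt) to give the diene diol (3S,4S)-3-(TBSO)-4-[(4R,5R)-5-ethenyl-2,2-dimethyl-1,3-dioxolan-4-yl]-2-methylidenebutane-1,4-diol F1. Its free hydroxyls relieve the crowding, and it is then cyclised with the second-generation Hoveyda–Grubbs catalyst (H2IMes)Cl2Ru=CH(C6H4-2-OiPr) in CH2Cl2 at 40 °C, which gives 17 directly.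

Step 13 (acetonide migration) may stop at an equilibrium mixture or erode the C6 silyl ether. The fallback sets out from 17 and comes back at 18. Instead of isomerising, the trans-acetonide is hydrolysed (80% aqueous AcOH, 40 °C) to the tetraol (1R,2S,3S,4S)-4-(TBSO)-5-(hydroxymethyl)cyclohex-5-ene-1,2,3-triol F2. The acetonide is then reinstalled with 2,2-dimethoxypropane and pyridinium p-toluenesulfonate in acetone at rt, where only the cis C4/C5 diol forms a stable five-membered ketal (any mixed ketal on the primary hydroxyl is lost on aqueous work-up), giving 18.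

**Further compounds**

F0 | step 8 | none | none
F1 | step 11 | (3S,4S)-3-(TBSO)-4-[(4R,5R)-5-ethenyl-2,2-dimethyl-1,3-dioxolan-4-yl]-2-methylidenebutane-1,4-diol | OCC(=C)[C@H](O[Si](C)(C)C(C)(C)C)[C@@H](O)[C@H]1OC(C)(C)O[C@@H]1C=C
F2 | step 13 | (1R,2S,3S,4S)-4-(TBSO)-5-(hydroxymethyl)cyclohex-5-ene-1,2,3-triol | OCC1=C[C@@H](O)[C@H](O)[C@H](O)[C@H]1O[Si](C)(C)C(C)(C)C
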